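**Plan**
Numbering: oxolane ring O1–C2(aryl)–C3(CH3)–C4–C5H2, with the carbinol carbon C7′ on C4. The target is (2S,3S,4R,7′R), that is 2,3-trans-3,4-cis.
Enabling feature: C3 and C4 are linked by the short path C3–C2–O1–C5–C4 and C7′ is benzylic. A C3 radical can therefore close the oxolane ring on a C4=C7′ styrene bond and pass the spin to C7′, where O2 is taken up.
Cuts: C7′–O and C3–C4 together (radical step) give a β-bromo cinnamyl ether. C4=C7′ (cross-metathesis) gives an allyl ether and 3,4-dimethoxystyrene. O1–C5 (imidate allylation) gives a bromohydrin, which comes from 3′,4′-dimethoxypropiophenone.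
Forward order: the chain C3–C2–O1–C5–C4=C7′ is built in four linear steps, and the only new ring, the oxolane, closes in the last step.
Stereochemistry: C2 comes from a CBS reduction, and C3, C4 and C7′ are relayed from C2 in the radical step. The C–Br centre is carried as both epimers because it is erased at the radical stage.

Key step: step 5

Remark: the cinnamyl unit is completed by metathesis after O-allylation, because an imidate of the electron-rich cinnamyl alcohol would ionise to an ambident allyl cation. Allyl 2,2,2-trichloroacetimidate and 3,4-dimethoxystyrene are taken as commercial.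

**Step 1**
Reactants: 1 3′,4′-dimethoxypropiophenone
Product: 2 (±)-2-bromo-1-(3,4-dimethoxyphenyl)propan-1-one
Conditions: CuBr2 (2.1 equiv), EtOAc/CHCl3 (1:1), reflux
Reagents that add atoms: copper dibromide CuBr2, [Cu+2].[Br-].[Br-]
Why: Heterogeneous α-bromination of an aryl ketone with CuBr2 brominates the enol only and should spare the electron-rich veratryl ring that Br2 would also attack; the new C–Br centre is racemic, which is harmless because it is destroyed in step 5.

**Step 2**
Reactants: 2 (±)-2-bromo-1-(3,4-dimethoxyphenyl)propan-1-one
Product: 3 (1R,2RS)-2-bromo-1-(3,4-dimethoxyphenyl)propan-1-ol (both bromide epimers, carbinol carbon R; this carbon is the future C2)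
Conditions: (R)-Me-CBS oxazaborolidine (10 mol %), BH3·SMe2 (1.0 equiv), THF, −20 °C, slow addition of 2; MeOH quench
Reagents that add atoms: none
Why: In this Corey–Bakshi–Shibata reduction the ketone should bind to the catalyst–borane adduct with the aryl group as the large flank, so that hydride reaches the Si face and gives the (1R)-carbinol (the sense known for phenacyl halides, (R)-catalyst to (R)-halohydrin), both enantiomers of 2 being reduced to a pair of bromide epimers with a common carbinol configuration.

**Step 3**
Reactants: 3 (1R,2RS)-2-bromo-1-(3,4-dimethoxyphenyl)propan-1-ol; 4 allyl 2,2,2-trichloroacetimidate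
Product: 5 4-[(1R,2RS)-2-bromo-1-(prop-2-en-1-yloxy)propyl]-1,2-dimethoxybenzene
Conditions: 4 (2 equiv), TfOH (5 mol %), 4 Å MS, cyclohexane/CH2Cl2 (2:1), 0 °C to rt
Reagents that add atoms: none
Why: Acid-catalysed O-alkylation with a trichloroacetimidate transfers the allyl group without any base, so the bromohydrin cannot close to the epoxide, and the carbinol C–O bond is not broken, so the R centre is kept, benzylic ionisation being held back by the β-bromine and by the buffering effect of the basic imidate.

**Step 4**
Reactants: 5 4-[(1R,2RS)-2-bromo-1-(prop-2-en-1-yloxy)propyl]-1,2-dimethoxybenzene; 6 3,4-dimethoxystyrene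
Product: 7 4-[(1R,2RS)-2-bromo-1-{[(2E)-3-(3,4-dimethoxyphenyl)prop-2-en-1-yl]oxy}propyl]-1,2-dimethoxybenzene
Conditions: 6 (3 equiv), second-generation Grubbs catalyst (H2IMes)(PCy3)Cl2Ru=CHPh (3 mol %), 1,4-benzoquinone (10 mol %), CH2Cl2, 40 °C
Reagents that add atoms: none
Why: Olefin cross-metathesis of an unhindered terminal allyl ether with a styrene loses ethene and, being reversible, should settle on the conjugated (E)-alkene when 6 is in excess, while the secondary bromide and the benzylic ether are inert to the ruthenium carbene and benzoquinone suppresses allyl-to-propenyl isomerisation.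

**Step 5**
Reactants: 7 4-[(1R,2RS)-2-bromo-1-{[(2E)-3-(3,4-dimethoxyphenyl)prop-2-en-1-yl]oxy}propyl]-1,2-dimethoxybenzene
Product: 9 (R)-(3,4-dimethoxyphenyl)[(3R,4S,5S)-5-(3,4-dimethoxyphenyl)-4-methyloxolan-3-yl]methanol = (2S,3S,4R,7′R)-target, via C7′ hydroperoxide 8 (not isolated)
Conditions: Co(salen) = [N,N′-bis(salicylidene)ethane-1,2-diaminato]cobalt, C16H14CoN2O2 (divalent cobalt, 10 mol %), NaBH4 (2 equiv), aq NaOH (1 equiv), EtOH, high dilution, slow stream of air diluted with N2, 40 °C; chromatography
Reagents that add atoms: dioxygen (from air), O=O
Why: NaBH4 reduces Co(salen) to its monovalent cobalt form, which removes bromine from either epimer of 7 by way of a weak secondary alkyl–cobalt bond, so both epimers give the same planar C3 radical; this adds to C4 of the styrene-type alkene, the benzylic C7′ radical so formed combines with O2, and the peroxyl species is reduced through hydroperoxide 8 to the carbinol by the borohydride present. The closest known reaction type is the oxygenative radical cyclisation of β-halo allyl ethers with cobalt Schiff-base complexes, borohydride and air. The oxolane ring closes in the 5-exo-trig mode (C3–C4 bond), preferred over 6-endo by orbital overlap and because only the exo mode gives a benzylic radical. In the chair-like transition state the aryl group on the fixed C2 centre lies pseudo-equatorial and ends trans to the new C4 branch, while the methyl group on the radical carbon turns away from that aryl group and ends cis to the C4 branch, as is usual for hexenyl radicals substituted at the radical carbon, which sets C3 as S and C4 as R (C2 is untouched; its descriptor changes from R to S only because bromine leaves the neighbouring carbon). At the planar C7′ radical, allylic A(1,3) strain with the ortho hydrogens holds C4–H in the plane on the aryl side, C3 with its methyl group shields one face and O2 enters past C5H2 on the other, which gives 7′R. The step needs ring closure to outrun O2 capture and reduction at C3, which the styrene acceptor, the ether oxygen in the chain and the low O2 concentration should secure, and it needs the trans,cis mode and one C7′ face, both of which should be favoured only moderately, so minor diastereomers are removed by chromatography.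

**Compound list**
1 | 3′,4′-dimethoxypropiophenone | CCC(=O)c1ccc(OC)c(OC)c1 | starting material
2 | (±)-2-bromo-1-(3,4-dimethoxyphenyl)propan-1-one | CC(Br)C(=O)c1ccc(OC)c(OC)c1 | intermediate
3 | (1R,2RS)-2-bromo-1-(3,4-dimethoxyphenyl)propan-1-ol | COc1ccc([C@@H](O)C(C)Br)cc1OC | intermediate
4 | allyl 2,2,2-trichloroacetimidate | C=CCOC(=N)C(Cl)(Cl)Cl | starting material
5 | 4-[(1R,2RS)-2-bromo-1-(prop-2-en-1-yloxy)propyl]-1,2-dimethoxybenzene | COc1ccc([C@@H](OCC=C)C(C)Br)cc1OC | intermediate
6 | 3,4-dimethoxystyrene | C=Cc1ccc(OC)c(OC)c1 | starting material
7 | 4-[(1R,2RS)-2-bromo-1-{[(2E)-3-(3,4-dimethoxyphenyl)prop-2-en-1-yl]oxy}propyl]-1,2-dimethoxybenzene | COc1ccc([C@@H](OC/C=C/c2ccc(OC)c(OC)c2)C(C)Br)cc1OC | intermediate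
8 | (2S,3S,4R,7′R)-C7′ hydroperoxide of the cyclised product (not isolated) | COc1ccc([C@H]2OC[C@H]([C@@H](OO)c3ccc(OC)c(OC)c3)[C@@H]2C)cc1OC | intermediate
9 | (R)-(3,4-dimethoxyphenyl)[(3R,4S,5S)-5-(3,4-dimethoxyphenyl)-4-methyloxolan-3-yl]methanol | COc1ccc([C@H]2OC[C@H]([C@@H](O)c3ccc(OC)c(OC)c3)[C@@H]2C)cc1OC | target

**Step count**
Total step count: 5
Longest linear sequence: 5 steps (1 → 2 → 3 → 5 → 7 → 9)

**Steps most likely to fail**

(a) Step 5. Oxygen capture at the C7′ radical may show poor facial selectivity. Part of the peroxide may also collapse under base to the ketone, which borohydride would reduce with the opposite sense.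

The fallback sets out from 7 and moves control of C7′ from the radical to a ketone. The cyclisation is run as in step 5, but the ring-correct fraction is kept as a mixture of 9 and its (7′S)-epimer F1. This mixture is oxidised with Dess–Martin periodinane (NaHCO3, CH2Cl2) to the aryl ketone F2, which erases C7′ while the non-basic medium protects the epimerisable C4.

Reduction with the appropriate Me-CBS oxazaborolidine enantiomer and BH3·SMe2, with the aryl group as the large flank, should then deliver 7′R and return to 9. The catalyst has to override the substrate's own 1,2-induction, which by the same conformational argument should favour 7′S with simple hydrides.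

(b) Step 3. The acid may ionise the electron-rich benzylic C–O bond and erode the future C2 centre. This would go unnoticed, because the bromide carbon is a mixture. The hindered carbinol may also react so slowly that the imidate rearranges instead.

The fallback sets out from 3 and replaces acid activation by π-allyl-palladium chemistry. Allyl chloroformate and pyridine (CH2Cl2, 0 °C) give the mixed allyl carbonate F3. Pd(PPh3)4 (zerovalent palladium, 5 mol %, THF) then ionises the allyl carbonate, CO2 is lost, and the alkoxide/π-allyl ion pair collapses in a decarboxylative Tsuji–Trost O-allylation. This returns to 5 under neutral conditions without touching the carbinol C–O bond.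

(c) Step 2. The catalyst may differentiate poorly between the aryl flank and the branched CHBrCH3 flank. Enantioselectivity would then be incomplete and different for the two enantiomers of 2.

The fallback sets out from 2 and replaces asymmetric reduction by kinetic resolution. NaBH4 (MeOH, 0 °C) gives the stereorandom bromohydrin F4. Acylative resolution follows with (R)-benzotetramisole (cat.), propanoic anhydride and iPr2NEt (CHCl3, 0 °C). This catalyst class works best for benzylic carbinols with a branched alkyl side.

By analogy with 1-arylalkanols it should acylate the 1S series to the (1S)-propanoate F5 and leave the 1R alcohol. Run slightly past half conversion and chromatographed, the recovered alcohol is 3.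

**Further compounds**
F1 | step 5 | (S)-(3,4-dimethoxyphenyl)[(3R,4S,5S)-5-(3,4-dimethoxyphenyl)-4-methyloxolan-3-yl]methanol | COc1ccc([C@H]2OC[C@H]([C@H](O)c3ccc(OC)c(OC)c3)[C@@H]2C)cc1OC
F2 | step 5 | (3,4-dimethoxyphenyl)[(3R,4S,5S)-5-(3,4-dimethoxyphenyl)-4-methyloxolan-3-yl]methanone | COc1ccc([C@H]2OC[C@H](C(=O)c3ccc(OC)c(OC)c3)[C@@H]2C)cc1OC
F3 | step 3 | allyl (1R,2RS)-2-bromo-1-(3,4-dimethoxyphenyl)propyl carbonate | COc1ccc([C@@H](OC(=O)OCC=C)C(C)Br)cc1OC
F4 | step 2 | 2-bromo-1-(3,4-dimethoxyphenyl)propan-1-ol, all four stereoisomers | COc1ccc(C(O)C(C)Br)cc1OC
F5 | step 2 | (1S,2RS)-2-bromo-1-(3,4-dimethoxyphenyl)propyl propanoate | COc1ccc([C@H](OC(=O)CC)C(C)Br)cc1OC
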